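## Retrosynthetic overview
1. The target (11) ⇒ retro-aldol (C5–C9) and retro-oxa-Michael (C6–OH) ⇒ epoxy-enone aldehyde 10. Carbocycle A closes last, onto a finished ring B.
2. 10 ⇒ 1,3-carbonyl transposition of epoxy vinylogous ester 7. This unmasks the C4 ketone and expels the former phenol oxygen.
3. 7 ⇒ chromenone 6 ⇒ p-quinol 5 by a light-driven dehydrogenative oxa-Michael desymmetrisation (temporary pyran ring, fixes C3).
4. 5 ⇒ phenol 3 by singlet-oxygen dearomatisation (C3–O bond). 3 ⇒ L-tyrosinol + (E)-dec-2-enoic acid.
5. Ring order: ring B (from the arene) → temporary pyran → oxirane → pyran opened → ring A.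

**Locants used throughout:** C1 = CHN, C2 = CH2, C3 = former ipso carbon, C4/C8 = former ortho carbons, C5/C7 = former meta carbons, C6 = former para carbon, C9 = CH2OH carbon of tyrosinol. In these locants the target is 1S,3S,5S,6S,7S,8S,9R.

**Assumption:** L-tyrosinol hydrochloride and (E)-dec-2-enoic acid are purchased. Compounds 4 and 8 are numbered but processed in situ, so they are not counted as steps. Compound 10 is drawn as the open aldehyde although it rests as its spiro-lactol.

## Route

**Step 1**
- Reactants: 1 L-tyrosinol hydrochloride; 2 (E)-dec-2-enoic acid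
- Product: 3 (E)-N-[(2S)-1-hydroxy-3-(4-hydroxyphenyl)propan-2-yl]dec-2-enamide
- Conditions: EDC·HCl, HOBt, iPr2NEt, DMF, 0 °C → rt
- Reagents that add atoms: (E)-dec-2-enoic acid (2), CCCCCCC/C=C/C(=O)O
- Why: Carbodiimide amide coupling; the amine out-competes the phenol and the primary alcohol, and the purchased C1 (S) centre is not touched.

**Step 2**
- Reactants: 3
- Product: 5 (E)-N-[(2S)-1-hydroxy-3-(1-hydroxy-4-oxocyclohexa-2,5-dien-1-yl)propan-2-yl]dec-2-enamide, formed via the 4-hydroperoxydienone 4 (not isolated)
- Conditions: O2 (1 atm), rose bengal (1 mol %), 530 nm LEDs, MeOH–pH 8 phosphate buffer, 0 °C; then Me2S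
- Reagents that add atoms: dioxygen, O=O (one O retained)
- Why: Photosensitised singlet-oxygen dearomatisation of a p-alkylphenol attacks the ipso carbon to give the p-peroxyquinol, which Me2S reduces; C3 stays prochiral (two equivalent enone arms) and the electron-poor enamide is inert to 1O2.

**Step 3**
- Reactants: 5
- Product: 6 (E)-N-[(3S,4aS)-4a-hydroxy-7-oxo-3,4,4a,7-tetrahydro-2H-chromen-3-yl]dec-2-enamide (C1 S, C3 S; amide and C3–OH cis on the pyran)
- Conditions: 4CzIPN (2 mol %), Co(dmgH)2(py)Cl (5 mol %), K3PO4 (20 mol %), MeCN, 456 nm LEDs, N2, 25 °C (–H2)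
- Reagents that add atoms: none
- Why: Proposed new method: catalytic base triggers reversible 6-exo oxa-Michael addition of the primary alkoxide to one of the two diastereotopic enone arms through a chair transition state with the amide equatorial and axial C–O attack (this sets C3 = S), the resulting cross-conjugated dienolate is oxidised by excited 4CzIPN to the C5 α-keto radical, Co(II) removes the only adjacent hydrogen (the oxygen-weakened C4–H), and Co(III)–H is protonated to H2 while the photocatalyst radical anion regenerates Co(II), so the adduct is locked irreversibly as the vinylogous ester; the closest known reaction types are acid- or base-mediated oxa-Michael cyclisation of p-quinols, Pd(II) Wacker-type oxidative oxa-Michael reactions, and photoredox/cobaloxime acceptorless dehydrogenation of enamines.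

**Step 4**
- Reactants: 6
- Product: 7, the C7–C8 epoxide of 6 with the oxirane O cis to C3–OH (C1 S, C3 S, C7 R, C8 S)
- Conditions: t-BuOOH (decane), DBU, CH2Cl2, 0 °C
- Reagents that add atoms: tert-butyl hydroperoxide, CC(C)(C)OO (one O)
- Why: Weitz–Scheffer nucleophilic epoxidation; the alkoxy-substituted arm is deactivated as a vinylogous ester, so only C7=C8 reacts, and peroxide attacks C8 on the face of the small, hydrogen-bonding C3–OH (anti to C2H2) as is usual for p-quinols, while the amide cannot reach C8 for aza-Michael addition.

**Step 5**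
- Reactants: 7
- Product: 9 (E)-N-{(2S)-1-hydroxy-3-[(1S,2S,6S)-2-hydroxy-3-oxo-7-oxabicyclo[4.1.0]hept-4-en-2-yl]propan-2-yl}dec-2-enamide, formed via allylic alcohol 8 (not isolated)
- Conditions: NaBH4, CeCl3·7H2O, MeOH, –78 °C; then 5% aq oxalic acid, THF, 0 °C
- Reagents that add atoms: water, O (becomes the C4 ketone oxygen)
- Why: Luche 1,2-reduction (hydride anti to the oxirane) followed by Stork–Danheiser transposition; the 3-alkoxy allylic alcohol ionises under very mild acid, water adds at C4, the pyran opens, and the enone emerges as C4(=O)–C5=C6 with C3, C7 and C8 untouched.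

**Step 6**
- Reactants: 9
- Product: 10 (E)-N-{(2S)-1-oxo-3-[(1S,2S,6S)-2-hydroxy-3-oxo-7-oxabicyclo[4.1.0]hept-4-en-2-yl]propan-2-yl}dec-2-enamide (rests as the C3–O–C9 spiro-lactol)
- Conditions: Dess–Martin periodinane (1.05 equiv), NaHCO3, CH2Cl2, 0 °C
- Reagents that add atoms: none
- Why: Dess–Martin oxidation; the primary alcohol is the only oxidisable hydroxyl (the other is tertiary), one equivalent avoids lactone formation, and lactol formation shields the α-amido aldehyde from epimerisation.

**Step 7**
- Reactants: 10
- Product: 11 target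
- Conditions: K2CO3 (0.2 equiv), THF–H2O (1:1), 0 °C → rt
- Reagents that add atoms: water, O (becomes C6–OH)
- Why: Tandem oxa-Michael/intramolecular aldol; water adds to C6 anti to the chain (from the face carrying the oxirane O and C3–OH, which hydrogen-bond it), the C4 enolate attacks the aldehyde from the only face the three-atom tether can reach (sets C5), the chair closure keeps the amide equatorial with the aldehyde O held beside the enolate O by K+/H-bonding (C9–OH axial, cis to NH), and because every step is reversible the unstrained twin-chair product accumulates.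

## Compound list

| No. | Name | SMILES | Role |
|---|---|---|---|
| 1 | L-tyrosinol hydrochloride | N[C@@H](Cc1ccc(O)cc1)CO.Cl | starting material |
| 2 | (E)-dec-2-enoic acid | CCCCCCC/C=C/C(=O)O | starting material |
| 3 | N-decenoyl-L-tyrosinol | CCCCCCC/C=C/C(=O)N[C@@H](Cc1ccc(O)cc1)CO | intermediate |
| 4 | p-peroxyquinol (not isolated) | CCCCCCC/C=C/C(=O)N[C@@H](CC1(OO)C=CC(=O)C=C1)CO | intermediate |
| 5 | p-quinol | CCCCCCC/C=C/C(=O)N[C@@H](CC1(O)C=CC(=O)C=C1)CO | intermediate |
| 6 | 4a-hydroxychromen-7-one (vinylogous ester) | CCCCCCC/C=C/C(=O)N[C@@H]1COC2=CC(=O)C=C[C@@]2(O)C1 | intermediate |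
| 7 | epoxy vinylogous ester | CCCCCCC/C=C/C(=O)N[C@@H]1COC2=CC(=O)[C@@H]3O[C@@H]3[C@@]2(O)C1 | intermediate |
| 8 | allylic alcohol (not isolated) | CCCCCCC/C=C/C(=O)N[C@@H]1COC2=C[C@H](O)[C@@H]3O[C@@H]3[C@@]2(O)C1 | intermediate |
| 9 | transposed epoxy-enone alcohol | CCCCCCC/C=C/C(=O)N[C@@H](C[C@@]1(O)C(=O)C=C[C@@H]2O[C@@H]21)CO | intermediate |
| 10 | epoxy-enone aldehyde (⇌ spiro-lactol) | CCCCCCC/C=C/C(=O)N[C@@H](C[C@@]1(O)C(=O)C=C[C@@H]2O[C@@H]21)C=O | intermediate |
| 11 | target | CCCCCCC/C=C/C(=O)N[C@H]1C[C@@]2(O)C(=O)[C@H]([C@H](O)[C@@H]3O[C@@H]32)[C@H]1O | target |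

## Step count and main risks

Total steps: 7. Longest linear sequence: 7.

The three steps most likely to fail:

1. **Step 3 (new step).**
   - Risks: slow dienolate oxidation, Co–H attacking the enone or enamide, and modest arm selectivity.
   - Fallback (known chemistry, two thermal steps): p-TsOH-catalysed oxa-Michael cyclisation of 5 to the saturated cis-fused chromanone, then IBX (DMSO, 65 °C) or Saegusa–Ito dehydrogenation to 6.
2. **Step 5.**
   - Risk: the acid-labile vinyl epoxide may open or the ring may aromatise during transposition.
   - Fallback that avoids the cationic transposition: bis-epoxidise 5 (H2O2, NaOH), carry out a Wharton transposition (N2H4·H2O, AcOH), and oxidise the allylic alcohol with MnO2 to reach 9. The C3 epimers must then be separated.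
3. **Step 7.**
   - Risks: the wrong C6 epimer, a stalled aldol, and epoxide loss.
   - Fallback: carry the C6 oxygen from the hydride step instead of adding water.
     - Silylate 8 (TBSOTf, 2,6-lutidine).
     - Hydrolyse the enol ether with PPTS in wet acetone to the β-silyloxy ketone.
     - Oxidise the primary alcohol.
     - Close ring A by soft-enolisation aldol (MgBr2·OEt2, iPr2NEt).
     - Remove the TBS group with HF·pyridine.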